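The constants used here were set for the occasion; the run is a simulation.

Take four flasks that share their charges and differ in how those charges go in.

all flasks: free catalyst 0.28 mM; time 80 s
- larch: starting material 0.30 M; partner 0.285 M (fed, over 50 s); all else is in the flask from the start; the feed brings no volume worth counting
- cedar: starting material 0.30 M; partner 0.285 M; everything together at the start
- maple: starting material 0.30 M (fed, over 50 s); partner 0.285 M; all else is in the flask from the start; the feed brings no volume worth counting
- alder: starting material 0.30 M; partner 0.285 M (fed, over 5.0 s); all else is in the flask from the start; the feed brings no volume worth counting

    starting material + partner + free catalyst → free catalyst + target (k1 = 12700 M⁻² s⁻¹)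
    2 free catalyst → spent catalyst (k2 = 3260 M⁻¹ s⁻¹)
    partner → decomposed reagent (k3 = 0.0801 s⁻¹)

- two of one species on the left: rate k times its square, two consumed each time
- run time (larch): 80 s

- the flask with the highest amount of target, in percent of the starting material charged ("all alike" if they lie within 1.5 percentage points) (larch / cedar / maple / alder / all alike)
- final target, as a percentage of the starting material charged, in larch
- final target, as a percentage of the starting material charged, in cedar
- final target, as a percentage of the starting material charged, in maple
- final target, as a percentage of the starting material charged, in alder

**What dies first?** Free catalyst. Its first half-life by the dying step is 0.548 s, far shorter than the slow feed. After that it stands near one over twice the dying constant times the time, and its charge has dropped out of the expression.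

**What does partner face?** Two exits. Decomposition runs at 0.0801 s⁻¹, a lifetime of 12.5 s. Capture into target is a pseudo-first-order rate: the step's constant times starting material times free catalyst.

**What is nearly constant in maple?** That product. In maple starting material is fed in proportion to time while free catalyst falls as one over time, so time cancels and capture stands near 0.0117 s⁻¹. The partner lifetime is shorter than maple's feed, so in maple this frozen rate covers the partner's working life. Maple's partner therefore splits by 12.7%: that is the capture share, capture rate over capture plus decomposition. I reckon maple's target at 12.1% of the starting material charged.

**Where is that weak?** The frozen rate subtracts nothing for maple's starting material already reacted, so I call the reckoned target a high figure.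

**And the others?** With starting material at full charge, capture falls through the decomposition rate near 7.30 s. Alder's feed ends before that, and larch's ends after it. Cedar starts at 1.07 s⁻¹, above both rates. My order is cedar, alder, larch, maple.

The forecast names cedar, holding that “Anything delaying reagent contact loses out”. It gives cedar 57.5%, alder 41.6%, larch 19.2% and maple 9%, which for maple is below my figure.

The simulation gives cedar 57.5%, alder 41.9%, larch 19.3% and maple 8.68%, so cedar leads.

Maple's target comes to 9.14% of the partner charged, below the frozen capture share. At 7.79 s in maple decomposition uses partner 9.7 times as fast as capture, against 6.85 from the frozen rate.

For a neighbour flask, like maple but with 0.11 M of partner, I reckon with the same capture share, which gives 4.67% of the starting material charged. Computed, that neighbour gives 3.78%, below the reckoning, as in maple.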